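**Retrosynthetic overview**

1. Numbering: decalin C1–C10 (C4 = quaternary carbon bearing the chain, C5=C10 = tetrasubstituted alkene, C8 = CHMe, C9 = C(Me)CH2Ar), chain C11–C22 counted from C4. The last bonds are the two aryl O–S bonds, then C12–C13 by B-alkyl Suzuki coupling of a C4-vinyl decalin with an (E)-vinyl iodide made from geraniol (Sharpless epoxidation, Payne/thiolate inversion at C17, propargylation, carboalumination).
2. Ring B is carried as a benzene ring. Birch reduction of a C9 benzoate gives C5=C10, cuts the para C6–O ether (freeing C11–OH) and leaves a C8 enol ether. C9–Me comes from catalytic asymmetric phase-transfer methylation, C8–Me from hydroxyl-directed hydrogenation, the aryl group from an aryllithium and the C9 aldehyde.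
3. Key disconnection: ring A (C1–C5, C10) comes from the four-membered ring of a benzocyclobutenone (C1, C2, C5, C10). Rhodium stitches the two olefin carbons of a tethered 2-methylallyl ether (C3, C4) into the C5–C2 bond and sets quaternary C4.
4. Enabling feature: C4 carries a methyl group and a one-carbon arm (C11) that lies peri to C6, and C5=C10 can be two carbons of an arene. A C6–O–C11 ether therefore holds the 2-methylallyl unit (C3, C4, 4-Me, C11) against the aryl–acyl bond; the tether oxygen later leaves C6 in the Birch step and stays on C11 as the handle for the chain.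
5. Ring order: benzene (future ring B) → cyclobutenone → ring A plus a temporary dihydrofuran → dearomatised ring B.

Key step: step 4

Assumption: the target is drawn as the free bis(hydrogen sulfate); it is generated as its dipotassium salt and protonated only in the last work-up.
Assumption: the sense of induction in steps 4 and 9 is not asserted; in each, the ligand or catalyst is used as the enantiomer that delivers the drawn configuration.
Remark: conjugate bases (alkoxides, enolates, phenoxides) of numbered compounds are not numbered separately.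

**Route**

Step 1
Reactants: 1 2-bromo-5-methoxyphenol
Product: 2 1-bromo-4-methoxy-2-(methoxymethoxy)benzene
Conditions: MOMCl, i-Pr2NEt, CH2Cl2, 0 °C to rt
Reagents that add atoms: chloromethyl methyl ether, COCCl
Why: Williamson-type O-alkylation of the phenol gives a MOM ether that survives the amide base of the next step and falls off in its acidic work-up; no stereocentre is involved.

Step 2
Reactants: 2 1-bromo-4-methoxy-2-(methoxymethoxy)benzene; 3 1,1-dimethoxyethene
Product: 6 5-hydroxy-3-methoxybicyclo[4.2.0]octa-1,3,5-trien-7-one, via aryne 4 (not isolated), via cyclobutenone dimethyl acetal 5 (not isolated)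
Conditions: NaNH2, THF, rt to 50 °C; then 3 M HCl, THF, 45 °C
Reagents that add atoms: water, O
Why: Dehydrobromination (only one hydrogen is ortho to bromine) gives the aryne, which undergoes stepwise [2+2] cycloaddition with the ketene acetal, the nucleophilic CH2 adding to the aryne carbon remote from the OMOM group so that the acetal carbon ends up ortho to oxygen, and acid then hydrolyses the acetal and the phenolic MOM ether together.

Step 3
Reactants: 6 5-hydroxy-3-methoxybicyclo[4.2.0]octa-1,3,5-trien-7-one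
Product: 7 3-methoxy-5-[(2-methylprop-2-en-1-yl)oxy]bicyclo[4.2.0]octa-1,3,5-trien-7-one
Conditions: 3-bromo-2-methylpropene, K2CO3, acetone, reflux
Reagents that add atoms: 3-bromo-2-methylprop-1-ene, C=C(C)CBr
Why: Williamson etherification under mild carbonate conditions that the strained ketone should tolerate attaches the 2-methylallyl unit (future C3, C4, 4-methyl and C11) to O6.

Step 4
Reactants: 7 3-methoxy-5-[(2-methylprop-2-en-1-yl)oxy]bicyclo[4.2.0]octa-1,3,5-trien-7-one
Product: 8 (2aS)-7-methoxy-2a-methyl-2a,3-dihydro-2H-naphtho[1,8-bc]furan-4(5H)-one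
Conditions: [Rh(cod)Cl]2 (5 mol%), DTBM-SEGPHOS (12 mol%, the enantiomer that delivers the (2aS) product), 1,4-dioxane, 130 °C, sealed tube
Reagents that add atoms: none
Why: Monovalent rhodium inserts into the strained cyclobutenone (net oxidative addition of the C5(aryl)–C2(acyl) bond) to give an aryl–rhodium–acyl metallacycle; the tethered 1,1-disubstituted olefin inserts into the Rh–aryl bond and C(sp3)–C(acyl) reductive elimination releases the ketone, so that C4 and C3 are stitched into the four-membered ring, which becomes six-membered ring A. The closest known reaction type is the rhodium-catalysed intramolecular carboacylation ("cut and sew") of 3-allyloxybenzocyclobutenones, including enantioselective cases with 1,1-disubstituted olefins that give quaternary centres. Ring closures: the dihydrofuran ring (O, C11, C4, C5, C6) forms by 5-exo-trig aryl-metalation of the olefin, and ring A (C1–C5, C10) by reductive elimination from the resulting seven-membered acyl–alkyl rhodacycle. The only new stereocentre, quaternary C4, is set in the olefin insertion under control of the chiral bisphosphine, since the substrate has no stereocentre. The step needs site selectivity for the C5–C2 over the C1–C2 bond, exo regiochemistry and suppression of decarbonylation: the short ether tether at C6, ortho to the aryl–acyl bond, lets only the aryl–rhodium–acyl metallacycle reach the olefin and forces the aryl group onto the substituted olefin carbon, and the chelating phosphine disfavours loss of CO.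

Step 5
Reactants: 8 (2aS)-7-methoxy-2a-methyl-2a,3-dihydro-2H-naphtho[1,8-bc]furan-4(5H)-one
Product: 9 (2aS)-7-methoxy-2a-methyl-2a,3,4,5-tetrahydro-2H-naphtho[1,8-bc]furan
Conditions: N2H4·H2O, KOH, diethylene glycol, 130 then 195 °C
Reagents that add atoms: none
Why: Wolff–Kishner (Huang-Minlon) reduction removes the C2 carbonyl, which has served as the acyl partner; quaternary C4 cannot epimerise.

Step 6
Reactants: 9 (2aS)-7-methoxy-2a-methyl-2a,3,4,5-tetrahydro-2H-naphtho[1,8-bc]furan
Product: 10 (2aS)-6-bromo-7-methoxy-2a-methyl-2a,3,4,5-tetrahydro-2H-naphtho[1,8-bc]furan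
Conditions: NBS, MeCN, 0 °C
Reagents that add atoms: N-bromosuccinimide, O=C1CCC(=O)N1Br
Why: Electrophilic aromatic bromination should go to C9, which is para to the ring oxygen and ortho to the methoxy group, rather than to the more crowded C7 between the two oxygens, as in the 4-bromination of resorcinol diethers.

Step 7
Reactants: 10 (2aS)-6-bromo-7-methoxy-2a-methyl-2a,3,4,5-tetrahydro-2H-naphtho[1,8-bc]furan
Product: 12 tert-butyl (2aS)-7-methoxy-2a-methyl-2a,3,4,5-tetrahydro-2H-naphtho[1,8-bc]furan-6-carboxylate, via aryllithium 11 (not isolated)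
Conditions: n-BuLi, THF, −78 °C; then Boc2O, −78 °C to rt
Reagents that add atoms: di-tert-butyl dicarbonate, CC(C)(C)OC(=O)OC(=O)OC(C)(C)C
Why: Bromine–lithium exchange and acylation of the aryllithium with Boc2O install the tert-butyl ester that steers the Birch reduction and later becomes the benzylic carbon.

Step 8
Reactants: 12 tert-butyl (2aS)-7-methoxy-2a-methyl-2a,3,4,5-tetrahydro-2H-naphtho[1,8-bc]furan-6-carboxylate
Product: 15 tert-butyl (5S)-5-(hydroxymethyl)-5-methyl-2-oxo-1,2,3,4,5,6,7,8-octahydronaphthalene-1-carboxylate (C1 epimers), via ring-opened aromatic ester 13 (not isolated), via dihydro enol ether 14 (not isolated)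
Conditions: Li, NH3(l), THF, t-BuOH (2.5 equiv), −78 °C; NH4Cl; then 1 M HCl, THF, 0 °C to rt
Reagents that add atoms: water, O
Why: Birch reduction of the benzoate: the first two-electron reduction protonates C6 (para to the ester) and the dienolate expels the C6 alkoxide (the known hydrogenolysis of a para-alkoxy group of benzoates), which re-aromatises the ring and frees C11–O−; the second reduction gives the 1,4-dihydro ester with the double bonds on the substituted carbons (C5=C10, C7=C8), and mild acid hydrolyses the enol ether to the C8 ketone without touching C4.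

Step 9
Reactants: 15 tert-butyl (5S)-5-(hydroxymethyl)-5-methyl-2-oxo-1,2,3,4,5,6,7,8-octahydronaphthalene-1-carboxylate
Product: 16 tert-butyl (1S,5S)-5-(hydroxymethyl)-1,5-dimethyl-2-oxo-1,2,3,4,5,6,7,8-octahydronaphthalene-1-carboxylate
Conditions: MeI, homochiral N-spiro bis(binaphthyl)ammonium bromide bearing 3,5-bis(trifluoromethyl)phenyl groups (2 mol%, one enantiomer, selected for (1S,5S)-16), sat. aq K2CO3, toluene, 0 °C, argon
Reagents that add atoms: iodomethane, CI
Why: Enantioselective phase-transfer alkylation of a cyclic beta-keto ester: the chiral ammonium cation pairs with the planar enolate, whose ketone and alkene flanks are well differentiated, and shields one face, so that C9 is set by the catalyst independently of the remote C4, while carbonate is too weak a base to alkylate the free alcohol.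

Step 10
Reactants: 16 tert-butyl (1S,5S)-5-(hydroxymethyl)-1,5-dimethyl-2-oxo-1,2,3,4,5,6,7,8-octahydronaphthalene-1-carboxylate
Product: 17 tert-butyl (1R,5S)-5-(hydroxymethyl)-1,5-dimethyl-2-methylidene-1,2,3,4,5,6,7,8-octahydronaphthalene-1-carboxylate
Conditions: Zn, CH2Br2, TiCl4, THF/CH2Cl2, 0 °C to rt
Reagents that add atoms: dibromomethane, BrCBr
Why: Takai–Lombardo methylenation, a non-basic carbonyl olefination that works on hindered ketones next to quaternary centres and leaves the tert-butyl ester alone, supplies the C8 methyl carbon.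

Step 11
Reactants: 17 tert-butyl (1R,5S)-5-(hydroxymethyl)-1,5-dimethyl-2-methylidene-1,2,3,4,5,6,7,8-octahydronaphthalene-1-carboxylate
Product: 18 tert-butyl (1R,5S)-5-[(benzyloxy)methyl]-1,5-dimethyl-2-methylidene-1,2,3,4,5,6,7,8-octahydronaphthalene-1-carboxylate
Conditions: NaH, BnBr, Bu4NI (cat.), THF/DMF, 0 °C to rt
Reagents that add atoms: benzyl bromide, BrCc1ccccc1
Why: Williamson benzylation of the neopentyl alcohol (no enolisable position remains) masks C11–OH with a group that the later dissolving-metal step removes at no extra cost.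

Step 12
Reactants: 18 tert-butyl (1R,5S)-5-[(benzyloxy)methyl]-1,5-dimethyl-2-methylidene-1,2,3,4,5,6,7,8-octahydronaphthalene-1-carboxylate
Product: 19 {(1R,5S)-5-[(benzyloxy)methyl]-1,5-dimethyl-2-methylidene-1,2,3,4,5,6,7,8-octahydronaphthalen-1-yl}methanol
Conditions: LiAlH4, THF, reflux
Reagents that add atoms: none
Why: Hydride reduction of the hindered ester gives the neopentyl alcohol that serves first as directing group and then as precursor of the benzylic carbon.

Step 13
Reactants: 19 {(1R,5S)-5-[(benzyloxy)methyl]-1,5-dimethyl-2-methylidene-1,2,3,4,5,6,7,8-octahydronaphthalen-1-yl}methanol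
Product: 20 {(1R,2S,5S)-5-[(benzyloxy)methyl]-1,2,5-trimethyl-1,2,3,4,5,6,7,8-octahydronaphthalen-1-yl}methanol
Conditions: H2 (1 atm), [Ir(cod)(PCy3)(py)]PF6 (5 mol%), CH2Cl2, 0 °C to rt
Reagents that add atoms: none
Why: Hydroxyl-directed hydrogenation: the homoallylic hydroxymethyl group binds the cationic iridium and delivers hydrogen to the exocyclic alkene from its own face, which places the new C8 methyl cis to the C9 methyl, while the tetrasubstituted C5=C10 bond is too hindered to react.

Step 14
Reactants: 20 {(1R,2S,5S)-5-[(benzyloxy)methyl]-1,2,5-trimethyl-1,2,3,4,5,6,7,8-octahydronaphthalen-1-yl}methanol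
Product: 21 (1R,2S,5S)-5-[(benzyloxy)methyl]-1,2,5-trimethyl-1,2,3,4,5,6,7,8-octahydronaphthalene-1-carbaldehyde
Conditions: Dess–Martin periodinane, NaHCO3, CH2Cl2, rt
Reagents that add atoms: none
Why: Dess–Martin oxidation gives the non-enolisable neopentyl aldehyde under neutral conditions.

Step 15
Reactants: 22 hydroquinone
Product: 23 1,4-bis(methoxymethoxy)benzene
Conditions: NaH, MOMCl, DMF, 0 °C to rt
Reagents that add atoms: chloromethyl methyl ether, COCCl
Why: Double Williamson etherification gives the bis-MOM ether, whose oxygens direct the ortho-lithiation of the next step.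

Step 16
Reactants: 21 (1R,2S,5S)-5-[(benzyloxy)methyl]-1,2,5-trimethyl-1,2,3,4,5,6,7,8-octahydronaphthalene-1-carbaldehyde; 23 1,4-bis(methoxymethoxy)benzene
Product: 25 {(1R,2S,5S)-5-[(benzyloxy)methyl]-1,2,5-trimethyl-1,2,3,4,5,6,7,8-octahydronaphthalen-1-yl}[2,5-bis(methoxymethoxy)phenyl]methanol (carbinol epimers), via aryllithium 24 (not isolated)
Conditions: 23, n-BuLi, THF, 0 °C; then 21, −78 to 0 °C; NH4Cl
Reagents that add atoms: none
Why: Directed ortho-metalation of the bis-MOM ether and 1,2-addition of the aryllithium to the aldehyde form the C9–CH–aryl bond; the carbinol configuration is irrelevant because the oxygen is removed next.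

Step 17
Reactants: 25 {(1R,2S,5S)-5-[(benzyloxy)methyl]-1,2,5-trimethyl-1,2,3,4,5,6,7,8-octahydronaphthalen-1-yl}[2,5-bis(methoxymethoxy)phenyl]methanol
Product: 26 {(1S,5R,6S)-5-{[2,5-bis(methoxymethoxy)phenyl]methyl}-1,5,6-trimethyl-1,2,3,4,5,6,7,8-octahydronaphthalen-1-yl}methanol
Conditions: Li, NH3(l), THF, −78 to −40 °C; then NH4Cl
Reagents that add atoms: none
Why: Dissolving-metal hydrogenolysis cleaves the benzylic C–O bond of the carbinol and the O-benzyl ether at C11 in one operation through arene radical anions, while the aryl MOM ethers and the tetrasubstituted alkene should survive.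

Step 18
Reactants: 26 {(1S,5R,6S)-5-{[2,5-bis(methoxymethoxy)phenyl]methyl}-1,5,6-trimethyl-1,2,3,4,5,6,7,8-octahydronaphthalen-1-yl}methanol
Product: 27 (1S,5R,6S)-5-{[2,5-bis(methoxymethoxy)phenyl]methyl}-1,5,6-trimethyl-1,2,3,4,5,6,7,8-octahydronaphthalene-1-carbaldehyde
Conditions: Dess–Martin periodinane, NaHCO3, CH2Cl2, rt
Reagents that add atoms: none
Why: Dess–Martin oxidation of the neopentyl alcohol gives an aldehyde that can neither enolise nor move the beta,gamma-double bond because C4 is quaternary.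

Step 19
Reactants: 27 (1S,5R,6S)-5-{[2,5-bis(methoxymethoxy)phenyl]methyl}-1,5,6-trimethyl-1,2,3,4,5,6,7,8-octahydronaphthalene-1-carbaldehyde
Product: 28 2-{[(1R,2S,5R)-5-ethenyl-1,2,5-trimethyl-1,2,3,4,5,6,7,8-octahydronaphthalen-1-yl]methyl}-1,4-bis(methoxymethoxy)benzene
Conditions: Ph3PCH3Br, KN(SiMe3)2, THF, 0 °C to rt
Reagents that add atoms: methyltriphenylphosphonium bromide, C[P+](c1ccccc1)(c1ccccc1)c1ccccc1.[Br-]
Why: Wittig methylenation of the hindered aldehyde gives the C11=C12 vinyl group needed for hydroboration.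

Step 20
Reactants: 29 geraniol
Product: 30 (2R,3R)-2,3-epoxygeraniol
Conditions: Ti(OiPr)4 (5 mol%), D-(−)-diethyl tartrate (6 mol%), t-BuOOH, 4 Å molecular sieves, CH2Cl2, −20 °C
Reagents that add atoms: tert-butyl hydroperoxide, CC(C)(C)OO
Why: Sharpless asymmetric epoxidation of the allylic alcohol is selective for the 2,3-alkene and, with the D-tartrate, gives the (2R,3R)-epoxide.

Step 21
Reactants: 30 (2R,3R)-2,3-epoxygeraniol
Product: 31 (2R,3R)-3,7-dimethyl-1-(phenylsulfanyl)oct-6-ene-2,3-diol
Conditions: PhSH, 0.5 M aq NaOH, t-BuOH, 75 °C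
Reagents that add atoms: benzenethiol, Sc1ccccc1
Why: Payne rearrangement to the terminal epoxide (inversion at C2, the future C17) and irreversible opening by thiolate at C1 give the anti-diol pattern that a syn-dihydroxylation of the E-alkene could not give.

Step 22
Reactants: 31 (2R,3R)-3,7-dimethyl-1-(phenylsulfanyl)oct-6-ene-2,3-diol
Product: 33 (2R)-6-methyl-2-[(2S)-oxiran-2-yl]hept-5-en-2-ol, via sulfonium salt 32 (not isolated)
Conditions: Me3OBF4, CH2Cl2, 0 °C to rt; then 10% aq NaOH, 0 °C
Reagents that add atoms: none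
Why: S-Methylation makes a sulfonium leaving group that the neighbouring C2 alkoxide displaces (3-exo-tet) to give the terminal epoxide with both stereocentres untouched.

Step 23
Reactants: 33 (2R)-6-methyl-2-[(2S)-oxiran-2-yl]hept-5-en-2-ol
Product: 35 (5S,6R)-6,10-dimethylundec-9-en-1-yne-5,6-diol, via silyl alkyne diol 34 (not isolated)
Conditions: 1-(trimethylsilyl)propyne, n-BuLi, THF, −78 °C; then 33, DMPU, −78 to 0 °C; then K2CO3, MeOH, rt
Reagents that add atoms: 1-(trimethylsilyl)prop-1-yne, CC#C[Si](C)(C)C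
Why: The propargylic lithium reagent opens the terminal epoxide at its CH2 carbon (the silyl group suppresses allenyl products) and methanolysis removes the silyl group, which leaves C17 and C18 as set.

Step 24
Reactants: 35 (5S,6R)-6,10-dimethylundec-9-en-1-yne-5,6-diol
Product: 37 (1E,5S,6R)-1-iodo-2,6,10-trimethylundeca-1,9-diene-5,6-diol, via alkenylalane 36 (not isolated)
Conditions: AlMe3 (5 equiv), Cp2ZrCl2 (0.5 equiv), CH2Cl2, 0 °C to rt; then I2, THF, −30 °C
Reagents that add atoms: trimethylaluminium, C[Al](C)C; iodine, II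
Why: Zirconium-catalysed carboalumination (Negishi) adds methyl and aluminium syn across the terminal alkyne with the methyl on the inner carbon, and iodinolysis with retention gives the (E)-vinyl iodide, the hydroxyl groups being carried as aluminium alkoxides.

Step 25
Reactants: 28 2-{[(1R,2S,5R)-5-ethenyl-1,2,5-trimethyl-1,2,3,4,5,6,7,8-octahydronaphthalen-1-yl]methyl}-1,4-bis(methoxymethoxy)benzene; 37 (1E,5S,6R)-1-iodo-2,6,10-trimethylundeca-1,9-diene-5,6-diol
Product: 39 2-{[(1R,2S,5R)-5-[(3E,7S,8R)-7,8-dihydroxy-4,8,12-trimethyltrideca-3,11-dien-1-yl]-1,2,5-trimethyl-1,2,3,4,5,6,7,8-octahydronaphthalen-1-yl]methyl}-1,4-bis(methoxymethoxy)benzene, via alkylborane 38 (not isolated)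
Conditions: 28, 9-BBN-H, THF, rt; then 37, PdCl2(dppf) (5 mol%), AsPh3, Cs2CO3, DMF/H2O, rt
Reagents that add atoms: none
Why: Anti-Markovnikov hydroboration of the only unhindered alkene followed by B-alkyl Suzuki–Miyaura coupling forms C12–C13 with retention of the E geometry and tolerates the free diol.

Step 26
Reactants: 39 2-{[(1R,2S,5R)-5-[(3E,7S,8R)-7,8-dihydroxy-4,8,12-trimethyltrideca-3,11-dien-1-yl]-1,2,5-trimethyl-1,2,3,4,5,6,7,8-octahydronaphthalen-1-yl]methyl}-1,4-bis(methoxymethoxy)benzene
Product: 40 2-{[(1R,2S,5R)-5-[(3E,7S,8R)-7,8-dihydroxy-4,8,12-trimethyltrideca-3,11-dien-1-yl]-1,2,5-trimethyl-1,2,3,4,5,6,7,8-octahydronaphthalen-1-yl]methyl}benzene-1,4-diol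
Conditions: ZnBr2, n-PrSH, CH2Cl2, 0 °C, argon
Reagents that add atoms: none
Why: Lewis acid/thiol cleavage of the two aryl MOM acetals within minutes at 0 °C avoids protic acid that could cyclise the hydroxy-alkene or the hydroquinone onto the alkenes.

Step 27
Reactants: 40 2-{[(1R,2S,5R)-5-[(3E,7S,8R)-7,8-dihydroxy-4,8,12-trimethyltrideca-3,11-dien-1-yl]-1,2,5-trimethyl-1,2,3,4,5,6,7,8-octahydronaphthalen-1-yl]methyl}benzene-1,4-diol
Product: 41 CNP0442769.2, 2-{[(1R,2S,5R)-5-[(3E,7S,8R)-7,8-dihydroxy-4,8,12-trimethyltrideca-3,11-dien-1-yl]-1,2,5-trimethyl-1,2,3,4,5,6,7,8-octahydronaphthalen-1-yl]methyl}-1,4-phenylene bis(hydrogen sulfate)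
Conditions: KOt-Bu (2.1 equiv), DMF, −40 °C, degassed; SO3·NMe3 (2.5 equiv), −40 to 0 °C; then cold 0.1 M HCl, n-BuOH extraction
Reagents that add atoms: sulfur trioxide–trimethylamine complex, C[N+](C)(C)S(=O)(=O)[O-]
Why: O-Sulfation with the sulfur trioxide–amine complex: only the two phenols are deprotonated by two equivalents of alkoxide base, and the phenoxides should be sulfated far faster than the neutral secondary and tertiary alcohols.

**Compound list**

1 | 2-bromo-5-methoxyphenol | Oc1cc(OC)ccc1Br | starting material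
2 | 1-bromo-4-methoxy-2-(methoxymethoxy)benzene | COCOc1cc(OC)ccc1Br | intermediate
3 | 1,1-dimethoxyethene | C=C(OC)OC | starting material
4 | 5-methoxy-3-(methoxymethoxy)benzyne | COCOC1=CC(OC)=CC#C1 | intermediate
5 | 3,7,7-trimethoxy-5-(methoxymethoxy)bicyclo[4.2.0]octa-1,3,5-triene | COC1(OC)Cc2cc(OC)cc(OCOC)c12 | intermediate
6 | 5-hydroxy-3-methoxybicyclo[4.2.0]octa-1,3,5-trien-7-one | O=C1Cc2cc(OC)cc(O)c12 | intermediate
7 | 3-methoxy-5-[(2-methylprop-2-en-1-yl)oxy]bicyclo[4.2.0]octa-1,3,5-trien-7-one | O=C1Cc2cc(OC)cc(OCC(C)=C)c12 | intermediate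
8 | (2aS)-7-methoxy-2a-methyl-2a,3-dihydro-2H-naphtho[1,8-bc]furan-4(5H)-one | O1C[C@@]2(C)CC(=O)Cc3cc(OC)cc1c23 | intermediate
9 | (2aS)-7-methoxy-2a-methyl-2a,3,4,5-tetrahydro-2H-naphtho[1,8-bc]furan | O1C[C@@]2(C)CCCc3cc(OC)cc1c23 | intermediate
10 | (2aS)-6-bromo-7-methoxy-2a-methyl-2a,3,4,5-tetrahydro-2H-naphtho[1,8-bc]furan | O1C[C@@]2(C)CCCc3c(Br)c(OC)cc1c23 | intermediate
11 | [(2aS)-7-methoxy-2a-methyl-2a,3,4,5-tetrahydro-2H-naphtho[1,8-bc]furan-6-yl]lithium | O1C[C@@]2(C)CCCc3c([Li])c(OC)cc1c23 | intermediate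
12 | tert-butyl (2aS)-7-methoxy-2a-methyl-2a,3,4,5-tetrahydro-2H-naphtho[1,8-bc]furan-6-carboxylate | O1C[C@@]2(C)CCCc3c(C(=O)OC(C)(C)C)c(OC)cc1c23 | intermediate
13 | tert-butyl (5S)-5-(hydroxymethyl)-2-methoxy-5-methyl-5,6,7,8-tetrahydronaphthalene-1-carboxylate (present as lithium alkoxide) | OC[C@@]1(C)CCCc2c1ccc(OC)c2C(=O)OC(C)(C)C | intermediate
14 | tert-butyl (5S)-5-(hydroxymethyl)-2-methoxy-5-methyl-1,4,5,6,7,8-hexahydronaphthalene-1-carboxylate (C1 epimers) | OC[C@@]1(C)CCCC2=C1CC=C(OC)C2C(=O)OC(C)(C)C | intermediate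
15 | tert-butyl (5S)-5-(hydroxymethyl)-5-methyl-2-oxo-1,2,3,4,5,6,7,8-octahydronaphthalene-1-carboxylate (C1 epimers) | OC[C@@]1(C)CCCC2=C1CCC(=O)C2C(=O)OC(C)(C)C | intermediate
16 | tert-butyl (1S,5S)-5-(hydroxymethyl)-1,5-dimethyl-2-oxo-1,2,3,4,5,6,7,8-octahydronaphthalene-1-carboxylate | OC[C@@]1(C)CCCC2=C1CCC(=O)[C@@]2(C)C(=O)OC(C)(C)C | intermediate
17 | tert-butyl (1R,5S)-5-(hydroxymethyl)-1,5-dimethyl-2-methylidene-1,2,3,4,5,6,7,8-octahydronaphthalene-1-carboxylate | OC[C@@]1(C)CCCC2=C1CCC(=C)[C@@]2(C)C(=O)OC(C)(C)C | intermediate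
18 | tert-butyl (1R,5S)-5-[(benzyloxy)methyl]-1,5-dimethyl-2-methylidene-1,2,3,4,5,6,7,8-octahydronaphthalene-1-carboxylate | O(Cc1ccccc1)C[C@@]2(C)CCCC3=C2CCC(=C)[C@@]3(C)C(=O)OC(C)(C)C | intermediate
19 | {(1R,5S)-5-[(benzyloxy)methyl]-1,5-dimethyl-2-methylidene-1,2,3,4,5,6,7,8-octahydronaphthalen-1-yl}methanol | O(Cc1ccccc1)C[C@@]2(C)CCCC3=C2CCC(=C)[C@@]3(C)CO | intermediate
20 | {(1R,2S,5S)-5-[(benzyloxy)methyl]-1,2,5-trimethyl-1,2,3,4,5,6,7,8-octahydronaphthalen-1-yl}methanol | O(Cc1ccccc1)C[C@@]2(C)CCCC3=C2CC[C@H](C)[C@@]3(C)CO | intermediate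
21 | (1R,2S,5S)-5-[(benzyloxy)methyl]-1,2,5-trimethyl-1,2,3,4,5,6,7,8-octahydronaphthalene-1-carbaldehyde | O(Cc1ccccc1)C[C@@]2(C)CCCC3=C2CC[C@H](C)[C@@]3(C)C=O | intermediate
22 | hydroquinone | Oc1ccc(O)cc1 | starting material
23 | 1,4-bis(methoxymethoxy)benzene | COCOc1ccc(OCOC)cc1 | intermediate
24 | [2,5-bis(methoxymethoxy)phenyl]lithium | [Li]c1cc(OCOC)ccc1OCOC | intermediate
25 | {(1R,2S,5S)-5-[(benzyloxy)methyl]-1,2,5-trimethyl-1,2,3,4,5,6,7,8-octahydronaphthalen-1-yl}[2,5-bis(methoxymethoxy)phenyl]methanol (carbinol epimers) | O(Cc1ccccc1)C[C@@]2(C)CCCC3=C2CC[C@H](C)[C@@]3(C)C(O)c4cc(OCOC)ccc4OCOC | intermediate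
26 | {(1S,5R,6S)-5-{[2,5-bis(methoxymethoxy)phenyl]methyl}-1,5,6-trimethyl-1,2,3,4,5,6,7,8-octahydronaphthalen-1-yl}methanol | OC[C@@]1(C)CCCC2=C1CC[C@H](C)[C@@]2(C)Cc3cc(OCOC)ccc3OCOC | intermediate
27 | (1S,5R,6S)-5-{[2,5-bis(methoxymethoxy)phenyl]methyl}-1,5,6-trimethyl-1,2,3,4,5,6,7,8-octahydronaphthalene-1-carbaldehyde | O=C[C@@]1(C)CCCC2=C1CC[C@H](C)[C@@]2(C)Cc3cc(OCOC)ccc3OCOC | intermediate
28 | 2-{[(1R,2S,5R)-5-ethenyl-1,2,5-trimethyl-1,2,3,4,5,6,7,8-octahydronaphthalen-1-yl]methyl}-1,4-bis(methoxymethoxy)benzene | C=C[C@@]1(C)CCCC2=C1CC[C@H](C)[C@@]2(C)Cc3cc(OCOC)ccc3OCOC | intermediate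
29 | geraniol | CC(C)=CCC/C(C)=C/CO | starting material
30 | (2R,3R)-2,3-epoxygeraniol, [(2R,3R)-3-methyl-3-(4-methylpent-3-en-1-yl)oxiran-2-yl]methanol | OC[C@H]1O[C@]1(C)CCC=C(C)C | intermediate
31 | (2R,3R)-3,7-dimethyl-1-(phenylsulfanyl)oct-6-ene-2,3-diol | CC(C)=CCC[C@@](C)(O)[C@@H](O)CSc1ccccc1 | intermediate
32 | [(2R,3R)-2,3-dihydroxy-3,7-dimethyloct-6-en-1-yl](methyl)(phenyl)sulfonium tetrafluoroborate | CC(C)=CCC[C@@](C)(O)[C@@H](O)C[S+](C)c1ccccc1.F[B-](F)(F)F | intermediate
33 | (2R)-6-methyl-2-[(2S)-oxiran-2-yl]hept-5-en-2-ol | CC(C)=CCC[C@@](C)(O)[C@@H]1CO1 | intermediate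
34 | (5S,6R)-6,10-dimethyl-1-(trimethylsilyl)undec-9-en-1-yne-5,6-diol | CC(C)=CCC[C@@](C)(O)[C@@H](O)CCC#C[Si](C)(C)C | intermediate
35 | (5S,6R)-6,10-dimethylundec-9-en-1-yne-5,6-diol | CC(C)=CCC[C@@](C)(O)[C@@H](O)CCC#C | intermediate
36 | [(1E,5S,6R)-5,6-dihydroxy-2,6,10-trimethylundeca-1,9-dien-1-yl]dimethylalane (hydroxyl groups present as aluminium alkoxides) | CC(C)=CCC[C@@](C)(O)[C@@H](O)CC/C(C)=C/[Al](C)C | intermediate
37 | (1E,5S,6R)-1-iodo-2,6,10-trimethylundeca-1,9-diene-5,6-diol | CC(C)=CCC[C@@](C)(O)[C@@H](O)CC/C(C)=C/I | intermediate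
38 | 9-(2-{5-[2,5-bis(methoxymethoxy)benzyl]-1,5,6-trimethyl-1,2,3,4,5,6,7,8-octahydronaphthalen-1-yl}ethyl)-9-borabicyclo[3.3.1]nonane, configuration as in 28 | C1CCC2CCCC1B2CC[C@@]3(C)CCCC4=C3CC[C@H](C)[C@@]4(C)Cc5cc(OCOC)ccc5OCOC | intermediate
39 | 2-{[(1R,2S,5R)-5-[(3E,7S,8R)-7,8-dihydroxy-4,8,12-trimethyltrideca-3,11-dien-1-yl]-1,2,5-trimethyl-1,2,3,4,5,6,7,8-octahydronaphthalen-1-yl]methyl}-1,4-bis(methoxymethoxy)benzene | CC(C)=CCC[C@@](C)(O)[C@@H](O)CC/C(C)=C/CC[C@@]1(C)CCCC2=C1CC[C@H](C)[C@@]2(C)Cc1cc(OCOC)ccc1OCOC | intermediate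
40 | 2-{[(1R,2S,5R)-5-[(3E,7S,8R)-7,8-dihydroxy-4,8,12-trimethyltrideca-3,11-dien-1-yl]-1,2,5-trimethyl-1,2,3,4,5,6,7,8-octahydronaphthalen-1-yl]methyl}benzene-1,4-diol | CC(C)=CCC[C@@](C)(O)[C@@H](O)CC/C(C)=C/CC[C@@]1(C)CCCC2=C1CC[C@H](C)[C@@]2(C)Cc1cc(O)ccc1O | intermediate
41 | CNP0442769.2, the 1,4-phenylene bis(hydrogen sulfate) of 40 | CC(C)=CCC[C@@](C)(O)[C@@H](O)CC/C(C)=C/CC[C@@]1(C)CCCC2=C1CC[C@H](C)[C@@]2(C)Cc1cc(OS(=O)(=O)O)ccc1OS(=O)(=O)O | target

**Step count and risks**

Total step count: 27. Longest linear sequence: 21 steps (steps 1–14, 16–19 and 25–27); step 15 and steps 20–24 are side branches.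

Steps most likely to fail:

1. Step 8. The ester may be over-reduced, the ortho-methoxy group may be lost by hydrogenolysis, or the ether may open by alkyl–oxygen cleavage and leave a C6 phenoxide that resists further reduction. Fallback: the dearomatisation is run on the lithium carboxylate, the substrate class for which reductive loss of a para-alkoxy group is best known, and the ester is introduced afterwards. Setting out from bromide 10, bromine–lithium exchange (n-BuLi, THF, −78 °C) and quenching with CO2 would give (2aS)-7-methoxy-2a-methyl-2a,3,4,5-tetrahydro-2H-naphtho[1,8-bc]furan-6-carboxylic acid F1. Its reduction with Li in NH3/THF/t-BuOH and careful acidification to pH 5 would give (5S)-5-(hydroxymethyl)-2-methoxy-5-methyl-1,4,5,6,7,8-hexahydronaphthalene-1-carboxylic acid F2. Neutral esterification with O-tert-butyl-N,N′-diisopropylisourea in CH2Cl2 would give the enol ether ester 14, and 1 M HCl in THF brings the sequence back to the route at 15.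

2. Step 9. The ion pair may discriminate poorly between the faces of this extended enolate (C4 is too remote to help), or O-methylation may compete. Fallback: auxiliary control in place of catalyst control. Setting out from 15, condensation with L-valine tert-butyl ester (toluene, molecular sieves) would give tert-butyl (5S)-2-{[(2S)-1-tert-butoxy-3-methyl-1-oxobutan-2-yl]amino}-5-(hydroxymethyl)-5-methyl-3,4,5,6,7,8-hexahydronaphthalene-1-carboxylate F3. Deprotonation with LiN(i-Pr)2 (excess, toluene, −78 °C), methylation with MeI, for which the choice of donor additive is known to select either face with the same auxiliary, and hydrolysis of the imine with aqueous acetic acid would return to the route at 16.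

3. Step 27. The C17 hydroxyl may be sulfated in competition, or the hydroquinone dianion may be oxidised by traces of oxygen. Fallback: the diol is masked for the duration of the sulfation. Setting out from 40, phenylboronic acid (toluene, MgSO4, rt) would give the cyclic phenylboronate of the 7,8-diol of 40 F4. SO3·pyridine in pyridine at 0 °C, which no longer requires the dianion, would then give the 1,4-phenylene bis(hydrogen sulfate) of that boronate F5. Transesterification with pinacol in aqueous NaHCO3 and acidification as in step 27 would come back to the route at 41.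

**Further compounds**

F1 | step 8 | (2aS)-7-methoxy-2a-methyl-2a,3,4,5-tetrahydro-2H-naphtho[1,8-bc]furan-6-carboxylic acid | O1C[C@@]2(C)CCCc3c(C(=O)O)c(OC)cc1c23
F2 | step 8 | (5S)-5-(hydroxymethyl)-2-methoxy-5-methyl-1,4,5,6,7,8-hexahydronaphthalene-1-carboxylic acid (C1 epimers) | OC[C@@]1(C)CCCC2=C1CC=C(OC)C2C(=O)O
F3 | step 9 | tert-butyl (5S)-2-{[(2S)-1-tert-butoxy-3-methyl-1-oxobutan-2-yl]amino}-5-(hydroxymethyl)-5-methyl-3,4,5,6,7,8-hexahydronaphthalene-1-carboxylate | OC[C@@]1(C)CCCC2=C1CCC(N[C@@H](C(C)C)C(=O)OC(C)(C)C)=C2C(=O)OC(C)(C)C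
F4 | step 27 | cyclic phenylboronate (2-phenyl-1,3,2-dioxaborolane) of the 7,8-diol of 40 | CC(C)=CCC[C@@]1(C)OB(c2ccccc2)O[C@H]1CC/C(C)=C/CC[C@@]3(C)CCCC4=C3CC[C@H](C)[C@@]4(C)Cc5cc(O)ccc5O
F5 | step 27 | 1,4-phenylene bis(hydrogen sulfate) of the boronate F4 | CC(C)=CCC[C@@]1(C)OB(c2ccccc2)O[C@H]1CC/C(C)=C/CC[C@@]3(C)CCCC4=C3CC[C@H](C)[C@@]4(C)Cc5cc(OS(=O)(=O)O)ccc5OS(=O)(=O)O
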